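Temperature is what differs between the flasks on this bench. Going up, the loss of target to over-reaction product gains on the catalysed step that makes target from substrate, because the activation energy of the loss, 75.0 kJ mol⁻¹, is higher than the 54.0 kJ mol⁻¹ of that step.

all flasks: substrate 0.40 M; catalyst 4.0 mM; time 10 min
- larch: temperature 35 °C
- birch: temperature 65 °C
- cedar: temperature 5 °C
- alder: temperature 95 °C

- the flask that comes out highest in amount of target, in percent of the substrate charged, or "all alike" when all lie within 1.5 percentage points (larch / birch / cedar / alder / all alike)
- target at the end, in percent of the substrate charged, larch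
- target at the end, in percent of the substrate charged, birch
- target at the end, in percent of the substrate charged, cedar
- target at the end, in percent of the substrate charged, alder

- the list of constants is for 5 °C, to be carried to other temperatures by the activation energies and enthalpies

    isomer of the product A ⇌ isomer of the product B (K1 = 2.9, k1 = 0.030 s⁻¹, Ea1 = 78.0 kJ mol⁻¹, ΔH1 = −17.0 kJ mol⁻¹)
    isomer of the product B ⇌ substrate (k2 = 6.1 × 10⁻⁴ s⁻¹, Ea2 = 75.0 kJ mol⁻¹)
    target + catalyst ⇌ isomer of the product A + catalyst, rate k3*[catalyst]*[target] forward; the back reaction follows from the equilibrium constant (K3 = 1.1, k3 = 0.38 L mol⁻¹ s⁻¹, Ea3 = 43.0 kJ mol⁻¹, ΔH3 = −19.0 kJ mol⁻¹)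
    target → over-reaction product (k4 = 0.0018 s⁻¹, Ea4 = 75.0 kJ mol⁻¹)
    substrate + catalyst ⇌ target + catalyst, rate k5*[substrate]*[catalyst] forward; the back reaction follows from the equilibrium constant (K5 = 2.2, k5 = 0.92 L mol⁻¹ s⁻¹, Ea5 = 54.0 kJ mol⁻¹, ΔH5 = −8.00 kJ mol⁻¹)
    (constants at 5 °C)

Each flask starts as substrate and catalyst, and the catalyst leaves its steps as it entered them. Material that reaches over-reaction product does not return, so the useful reckoning is of the fraction left. In cedar, c(target) with no feed falls to 0.5 of itself through the step to over-reaction product in 6.42 min; this time is the drain half-life. Over the 10 min of the run, an unfed stock of target in cedar keeps a fraction 34.0 % against that step.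

In alder the same step runs 2800 times faster than in cedar, so the drain half-life there is 0.139 s, far shorter than the run. My reckoning therefore puts cedar above alder. It stops there and gives no figure for cedar: target in cedar is made during the run, and a fraction left is not a yield. The note for the next person is short: keep cedar cold and read it on time, since its drain half-life is shorter than the run.

The forecast names cedar, with 13.2 % for cedar, 0.14 % for larch, 0 % for birch and 0 % for alder. Of birch and alder it says that over-reaction “destroys everything, leaving essentially zero”.

The simulation gives cedar as highest, with 13.3 % in cedar, 0.140 % in larch, 0 % in birch and 0 % in alder.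

In cedar at 10.0 min, target has its drain half-life of 6.42 min, while isomer of the product B has a half-life of 19 min by its forward step to substrate, a longer time, and the flask holds 44.7 % of isomer of the product B against 13.3 % of target. In the neighbour flask, cedar left until 40 min, the drain half-life takes an unfed 13.3 % of target down to 0.521 % by the step to over-reaction product, and the flask holds 6.27 %.

(The numbers belong to no real substance, and the outcome is calculated.)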